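Ring B is disconnected at C5–C6 (eudesmane numbering). Because the oxygen-bearing C4 of ring A adjoins ring-fusion C5, C4 at the ketone level makes C5 enolizable, and the C6 methylene can be an aldehyde carbon. An intramolecular aldol condensation of a ring-A diketo aldehyde therefore closes ring B and gives a bicyclic enedione whose two carbonyls are the two oxygenated ring carbons of the target (C4 and C9). The precursor, a 3-methyl-3-(4-oxobutanoyl)cyclohexanone, arises in two steps from 3-methylcyclohexenone by asymmetric conjugate addition (quaternary C10) and ozonolysis. Hydrogenation sets the trans fusion; the C4 carbinol, the axial C7 side chain (conjugate addition to the 7-en-9-one) and the C9 ester follow.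

Key step: step 3

Remark: eudesmane numbering is used (C10 = quaternary carbon with CH3-14; ring A = C1–C5 and C10; ring B = C5–C10; C4 carries OH and CH3-15; C11–C13 = side chain on C7; β = face of CH3-14), and (S)-3-methylpentanoic acid and hex-1-en-5-yne are assumed to be purchasable.

Step 1
Reactants: 1 3-methylcyclohex-2-en-1-one; 2 hex-1-en-5-yne
Product: 4 (S)-3-(hexa-1,5-dien-2-yl)-3-methylcyclohexan-1-one, via alkenylalane 3 (not isolated)
Conditions: 2, i-Bu2AlH, NiCl2(dppp) (3 mol%), THF, 0 °C to rt; then 1, Cu(OTf)2 (5 mol%), chiral sulfonate-bearing imidazolinium salt (NHC precursor, 5 mol%), THF, −30 °C; aq. potassium sodium tartrate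
Reagents that add atoms: none
Why: Nickel-catalysed α-selective hydroalumination of the terminal alkyne should give the 1,1-disubstituted alkenylalane, which adds to the β-methyl enone in a copper-catalysed asymmetric conjugate addition, the chiral NHC–copper complex selecting the enone face so that the ligand enantiomer is chosen to set quaternary C10 as (S).

Step 2
Reactants: 4 (S)-3-(hexa-1,5-dien-2-yl)-3-methylcyclohexan-1-one
Product: 5 (S)-4-(1-methyl-3-oxocyclohexyl)-4-oxobutanal
Conditions: O3, CH2Cl2/MeOH, −78 °C; Me2S, −78 °C to rt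
Reagents that add atoms: ozone [O-][O+]=O
Why: Ozonolysis with reductive work-up should cleave the 1,1-disubstituted alkene to the C9 ketone and the vinyl group to the C6 aldehyde (each losing formaldehyde) while the ring ketone and the quaternary C10 stay untouched.

Step 3
Reactants: 5 (S)-4-(1-methyl-3-oxocyclohexyl)-4-oxobutanal
Product: 6 (8aS)-8a-methyl-3,6,7,8-tetrahydronaphthalene-1,5(2H,8aH)-dione
Conditions: piperidine (0.3 equiv), AcOH (0.3 equiv), toluene (0.01 M), 80 °C
Reagents that add atoms: none
Why: Piperidinium acetate enolizes the C4 ketone toward C5 (enol or enamine) and activates the C6 aldehyde (iminium), C5 adds to C6, and the β-hydroxy (or β-amino) ketone eliminates by E1cB to give the C5=C6 enone conjugated with C4=O. The closest known reaction type is the intramolecular aldol (Knoevenagel-type) condensation of a keto aldehyde, the ring-closing half of a Robinson annulation. Ring B (C5, C6, C7, C8, C9, C10) closes in the 6-(enolexo)-exo-trig mode by forming the C5–C6 bond. No new stereocenter is formed, since C5 becomes trigonal and is set in step 4, and the non-enolizable quaternary C10 from step 1 is carried through unchanged. The step needs site selectivity among three carbonyl groups and four enolizable carbons: only the C5-to-C6 pairing gives a six-membered ring whose aldol can dehydrate to a conjugated enone, whereas the C8-to-C4, C3-to-C9 and C7-to-C4 aldols are bridged, could eliminate only to a bridgehead alkene, and should revert under the equilibrating conditions. Mild buffered catalysis is chosen so that the 4-oxobutanal unit does not dehydrate to a furan.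

Step 4
Reactants: 6 (8aS)-8a-methyl-3,6,7,8-tetrahydronaphthalene-1,5(2H,8aH)-dione
Product: 7 (4aR,8aS)-8a-methyloctahydronaphthalene-1,5-dione
Conditions: H2 (1 atm), Pd/C, EtOAc, rt
Reagents that add atoms: none
Why: Catalytic hydrogenation (syn addition on the catalyst surface) should occur on the α face of the trisubstituted C5=C6 bond, opposite the angular C10 methyl group as with steroidal 5-enes, so that H-5 ends up trans to CH3-14 and the trans-decalin results.

Step 5
Reactants: 7 (4aR,8aS)-8a-methyloctahydronaphthalene-1,5-dione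
Product: 8 (4aS,8aS)-8a-methyl-5-methylideneoctahydronaphthalen-1(2H)-one
Conditions: Ph3PCH3Br (1.3 equiv), KOt-Bu (1.2 equiv), THF, 0 °C to rt
Reagents that add atoms: methyltriphenylphosphonium bromide C[P+](c1ccccc1)(c1ccccc1)c1ccccc1.[Br-]
Why: Wittig methylenation with a near-stoichiometric amount of ylide should take the C4 ketone in preference to the C9 ketone, which is shielded by the adjacent quaternary C10, and any C5 epimerization through the C4 enolate is expected to drain through the faster-reacting trans ketone to the trans-fused alkene.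

Step 6
Reactants: 8 (4aS,8aS)-8a-methyl-5-methylideneoctahydronaphthalen-1(2H)-one
Product: 9 (4aR,5R,8aS)-5-hydroxy-5,8a-dimethyloctahydronaphthalen-1(2H)-one
Conditions: Co(acac)2 (20 mol%), PhSiH3, O2 (1 atm), THF, rt
Reagents that add atoms: dioxygen O=O
Why: Mukaiyama hydration (hydrogen-atom transfer to C15, then O2 capture of the tertiary C4 radical, Markovnikov) should deliver oxygen from the α face because the β-axial approach is blocked by the syn-axial C10 methyl group, giving the equatorial 4α-OH with CH3-15 axial.

Step 7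
Reactants: 9 (4aR,5R,8aS)-5-hydroxy-5,8a-dimethyloctahydronaphthalen-1(2H)-one
Product: 10 (4aR,5R,8aS)-5-hydroxy-5,8a-dimethyl-4a,5,6,7,8,8a-hexahydronaphthalen-1(4H)-one
Conditions: IBX, DMSO/toluene, 70 °C
Reagents that add atoms: none
Why: IBX dehydrogenation of the ketone should proceed through the only available enol (toward C8, since C10 is quaternary) to give the 7-en-9-one, the tertiary alcohol being inert to the oxidant.

Step 8
Reactants: 10 (4aR,5R,8aS)-5-hydroxy-5,8a-dimethyl-4a,5,6,7,8,8a-hexahydronaphthalen-1(4H)-one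
Product: 11 (3R,4aR,5R,8aS)-5-hydroxy-5,8a-dimethyl-3-(prop-1-en-2-yl)octahydronaphthalen-1(2H)-one
Conditions: isopropenylmagnesium bromide (3 equiv), CuBr·SMe2 (20 mol%), THF, −78 to −30 °C; aq. NH4Cl
Reagents that add atoms: isopropenylmagnesium bromide C=C(C)[Mg]Br
Why: Copper-catalysed 1,4-addition of the Grignard reagent should occur by stereoelectronically preferred axial attack at C7 of the conformationally locked trans-fused enone, that is on the α face, which sets the axial 7α side chain trans to CH3-14 (the first equivalent of reagent only deprotonates the tertiary alcohol).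

Step 9
Reactants: 11 (3R,4aR,5R,8aS)-5-hydroxy-5,8a-dimethyl-3-(prop-1-en-2-yl)octahydronaphthalen-1(2H)-one
Product: 12 (1S,3R,4aR,5R,8aS)-5,8a-dimethyl-3-(prop-1-en-2-yl)decahydronaphthalene-1,5-diol
Conditions: Li, liquid NH3/THF, −78 °C; solid NH4Cl
Reagents that add atoms: none
Why: Dissolving-metal reduction of the ketone should give the thermodynamically preferred equatorial 9β-alcohol (the axial 9α-alcohol would be syn-axial to the 7α-isopropenyl group), whereas hydride reagents would be steered to the wrong face, and the isolated alkene is not reduced.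

Step 10
Reactants: 12 (1S,3R,4aR,5R,8aS)-5,8a-dimethyl-3-(prop-1-en-2-yl)decahydronaphthalene-1,5-diol; 13 (S)-3-methylpentanoic acid
Product: 14 (1S,3R,4aR,5R,8aS)-5-hydroxy-5,8a-dimethyl-3-(prop-1-en-2-yl)decahydronaphthalen-1-yl (3S)-3-methylpentanoate
Conditions: DCC, DMAP (cat.), CH2Cl2, 0 °C to rt
Reagents that add atoms: none
Why: Steglich esterification should acylate the secondary equatorial 9β-OH and leave the tertiary 4-OH untouched, and the stereocenter of the acid, being β to the carbonyl, cannot epimerize.

Step 11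
Reactants: 14 (1S,3R,4aR,5R,8aS)-5-hydroxy-5,8a-dimethyl-3-(prop-1-en-2-yl)decahydronaphthalen-1-yl (3S)-3-methylpentanoate
Product: 16 (1S,3R,4aR,5R,8aS)-5-hydroxy-5,8a-dimethyl-3-(3-oxoprop-1-en-2-yl)decahydronaphthalen-1-yl (3S)-3-methylpentanoate, via allylic alcohol 15 (not isolated)
Conditions: SeO2 (cat.), t-BuOOH, CH2Cl2, rt; then MnO2, CH2Cl2, rt
Reagents that add atoms: tert-butyl hydroperoxide CC(C)(C)OO
Why: Riley allylic oxidation (ene reaction then [2,3]-shift) should functionalize the allylic methyl group of the isopropenyl unit in preference to the methine C7–H, and MnO2 then oxidizes the primary allylic alcohol to the enal without touching the tertiary alcohol or the ester.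

Step 12
Reactants: 16 (1S,3R,4aR,5R,8aS)-5-hydroxy-5,8a-dimethyl-3-(3-oxoprop-1-en-2-yl)decahydronaphthalen-1-yl (3S)-3-methylpentanoate
Product: 17 2-[(2R,4S,4aS,8R,8aR)-8-hydroxy-4a,8-dimethyl-4-{[(3S)-3-methylpentanoyl]oxy}decahydronaphthalen-2-yl]prop-2-enoic acid (CNP0471281.1)
Conditions: NaClO2, NaH2PO4, 2-methyl-2-butene, t-BuOH/H2O, rt
Reagents that add atoms: sodium chlorite [Na+].[O-]Cl=O
Why: Pinnick oxidation should convert the α-substituted acrolein into the acrylic acid under buffered conditions that spare the ester, the tertiary alcohol and the 1,1-disubstituted alkene, with 2-methyl-2-butene scavenging hypochlorite.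

Compound list
1 | 3-methylcyclohex-2-en-1-one | CC1=CC(=O)CCC1 | starting material
2 | hex-1-en-5-yne | C=CCCC#C | starting material
3 | diisobutyl(hexa-1,5-dien-2-yl)aluminium (alkenylalane, not isolated) | C=C(CCC=C)[Al](CC(C)C)CC(C)C | intermediate
4 | (S)-3-(hexa-1,5-dien-2-yl)-3-methylcyclohexan-1-one | C=C(CCC=C)[C@@]1(C)CCCC(=O)C1 | intermediate
5 | (S)-4-(1-methyl-3-oxocyclohexyl)-4-oxobutanal | O=CCCC(=O)[C@@]1(C)CCCC(=O)C1 | intermediate
6 | (8aS)-8a-methyl-3,6,7,8-tetrahydronaphthalene-1,5(2H,8aH)-dione (C4=O, C5=C6, C9=O) | C1CC(=O)[C@@]2(C)CCCC(=O)C2=C1 | intermediate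
7 | (4aR,8aS)-8a-methyloctahydronaphthalene-1,5-dione (trans-fused, 5α-H) | C1CC(=O)[C@@]2(C)CCCC(=O)[C@@H]2C1 | intermediate
8 | (4aS,8aS)-8a-methyl-5-methylideneoctahydronaphthalen-1(2H)-one | C1CC(=O)[C@@]2(C)CCCC(=C)[C@@H]2C1 | intermediate
9 | (4aR,5R,8aS)-5-hydroxy-5,8a-dimethyloctahydronaphthalen-1(2H)-one (4α-OH, 4β-CH3) | C1CC(=O)[C@@]2(C)CCC[C@@](C)(O)[C@@H]2C1 | intermediate
10 | (4aR,5R,8aS)-5-hydroxy-5,8a-dimethyl-4a,5,6,7,8,8a-hexahydronaphthalen-1(4H)-one (7-en-9-one) | C1=CC(=O)[C@@]2(C)CCC[C@@](C)(O)[C@@H]2C1 | intermediate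
11 | (3R,4aR,5R,8aS)-5-hydroxy-5,8a-dimethyl-3-(prop-1-en-2-yl)octahydronaphthalen-1(2H)-one (7α-isopropenyl) | C=C(C)[C@H]1CC(=O)[C@@]2(C)CCC[C@@](C)(O)[C@@H]2C1 | intermediate
12 | (1S,3R,4aR,5R,8aS)-5,8a-dimethyl-3-(prop-1-en-2-yl)decahydronaphthalene-1,5-diol (9β-OH) | C=C(C)[C@H]1C[C@H](O)[C@@]2(C)CCC[C@@](C)(O)[C@@H]2C1 | intermediate
13 | (S)-3-methylpentanoic acid | OC(=O)C[C@@H](C)CC | starting material
14 | (1S,3R,4aR,5R,8aS)-5-hydroxy-5,8a-dimethyl-3-(prop-1-en-2-yl)decahydronaphthalen-1-yl (3S)-3-methylpentanoate | C=C(C)[C@H]1C[C@H](OC(=O)C[C@@H](C)CC)[C@@]2(C)CCC[C@@](C)(O)[C@@H]2C1 | intermediate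
15 | (1S,3R,4aR,5R,8aS)-5-hydroxy-3-(3-hydroxyprop-1-en-2-yl)-5,8a-dimethyldecahydronaphthalen-1-yl (3S)-3-methylpentanoate (allylic alcohol, not isolated) | C=C(CO)[C@H]1C[C@H](OC(=O)C[C@@H](C)CC)[C@@]2(C)CCC[C@@](C)(O)[C@@H]2C1 | intermediate
16 | (1S,3R,4aR,5R,8aS)-5-hydroxy-5,8a-dimethyl-3-(3-oxoprop-1-en-2-yl)decahydronaphthalen-1-yl (3S)-3-methylpentanoate | C=C(C=O)[C@H]1C[C@H](OC(=O)C[C@@H](C)CC)[C@@]2(C)CCC[C@@](C)(O)[C@@H]2C1 | intermediate
17 | 2-[(2R,4S,4aS,8R,8aR)-8-hydroxy-4a,8-dimethyl-4-{[(3S)-3-methylpentanoyl]oxy}decahydronaphthalen-2-yl]prop-2-enoic acid (CNP0471281.1) | C=C(C(=O)O)[C@H]1C[C@H](OC(=O)C[C@@H](C)CC)[C@@]2(C)CCC[C@@](C)(O)[C@@H]2C1 | target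

Total step count: 12. Longest linear sequence: 12 steps (from 1 and 2 to 17).

Steps most likely to fail

Step 1. The hydroalumination may give poor α/β regiocontrol or touch the remote alkene, and the branched alkenyl group may add with eroded enantioselectivity. The fallback sets out from 1 and comes back at 4. The nucleophile is built regio-defined instead: 2,3-dibromopropene and allylmagnesium bromide give 2-bromohexa-1,5-diene F1. Bromine–lithium exchange (t-BuLi, Et2O, −78 °C) and transmetalation with Me2AlCl give dimethyl(hexa-1,5-dien-2-yl)aluminium F2. F2 is added to 1 with copper thiophene-2-carboxylate and a chiral phosphoramidite-type ligand to give 4.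

Step 5. The ylide may also methylenate the C9 ketone, or enolization of the C4 ketone may erode the trans ring fusion before olefination. The fallback sets out from 6 and comes back at 8. The C9 carbonyl is masked first: selective ketalization of the saturated ketone of 6 (ethylene glycol, p-TsOH, benzene), which the conjugated C4 carbonyl should resist, gives the C9 ethylene ketal of the enedione F3. Hydrogenation as in step 4 gives the trans-fused keto ketal F4. Wittig methylenation of the now single ketone gives the methylene ketal F5, and mild hydrolysis (PPTS, aqueous acetone) returns 8.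

Step 6. Oxygen capture by the planar C4 radical may show poor facial selectivity, or the radical may simply be reduced to the alkane. The fallback sets out from 8 and comes back at 9. Oxygen is delivered by a two-electron path: m-CPBA epoxidation from the α face gives the 4α,15-epoxide F6. LiAlH4 opens the epoxide at C15 and reduces the C9 ketone to give the 4α,9β-diol F7 (either C9 epimer serves). Dess–Martin oxidation of the secondary alcohol returns 9.

Further compounds
F1 | step 1 | 2-bromohexa-1,5-diene | C=C(Br)CCC=C
F2 | step 1 | dimethyl(hexa-1,5-dien-2-yl)aluminium | C=C(CCC=C)[Al](C)C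
F3 | step 5 | C9 ethylene ketal of enedione 6 | C1CC2(OCCO2)[C@@]3(C)CCCC(=O)C3=C1
F4 | step 5 | C9 ethylene ketal of trans-dione 7 | C1CC2(OCCO2)[C@@]3(C)CCCC(=O)[C@@H]3C1
F5 | step 5 | C9 ethylene ketal of methylene ketone 8 | C1CC2(OCCO2)[C@@]3(C)CCCC(=C)[C@@H]3C1
F6 | step 6 | 4α,15-epoxide of methylene ketone 8 | C1CC(=O)[C@@]2(C)CCC[C@@]3(OC3)[C@@H]2C1
F7 | step 6 | (1S,4aR,5R,8aS)-5,8a-dimethyldecahydronaphthalene-1,5-diol (4α,9β-diol) | C1C[C@H](O)[C@@]2(C)CCC[C@@](C)(O)[C@@H]2C1
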